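(The earlier runs and the new flask come from a simulation from invented constants; the scatter is artificial.)

The birch run, charged with too little coupling partner, shows where the substrate in this kind of flask goes.

| flask | substrate | coupling partner | remark | time |
|---|---|---|---|---|
| birch | 10 mM | 0.55 equiv | run made earlier |  |
| ash | 10 mM | 2.2 equiv | run made earlier |  |
| alder | 5 mM | 1.1 equiv | run made earlier |  |
| flask | 10 mM | 1.10 equiv |  | 20 min |

- birch (time / min: substrate / %, mono adduct / %, double product / %): 1.33: 80.2, 13.7, 0.5; 3.00: 62.2, 19.4, 0.9; 6.00: 43.3, 18.6, 1.1; 15.0: 21.6, 12.2, 1.6
- ash (time / min: substrate / %, mono adduct / %, double product / %): 4.00: 8.9, 45.3, 8.5; 8.00: 1.0, 34.4, 10.0; 12.0: 0, 27.1, 10.4; 15.0: 0.4, 22.7, 9.5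
- alder (time / min: substrate / %, mono adduct / %, double product / %): 4.00: 51.2, 30.8, 1.5; 8.00: 28.4, 33.7, 3.1; 12.0: 17.8, 34.1, 3.9; 15.0: 12.3, 32.8, 4.1

(scatter of a reading: 0.5 percentage points)

1. how much substrate there is at 20 min, in percent of the substrate charged
2. how much mono adduct there is at 20 min, in percent of the substrate charged
3. how much double product there is at 20 min, in percent of the substrate charged
4. how much triple product there is at 20 min, in percent of the substrate charged

- the earlier runs were read with a standard deviation of 0.5 percentage points

What does the unread material hold? At 15.0 min birch shows 21.6% substrate, 12.2% mono adduct and 1.6% double product, so 64.6% of the substrate sits in nothing we read. We take mono adduct, double product and triple product each to hold one substrate unit, with 1, 2 and 3 partner units. That leaves at most 0.396 equiv of partner for the unread share. The ratio 1.63 is the unread load g, substrate units per partner unit in the unread share, and it is a lower limit.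

How much triple product can the flask pay for? The forecast gives 1.5% substrate, 26% mono adduct, 6.5% double product and 20% triple product, assuming “double holds two and triple three” substrate units; there we differ. We accept its first three values, which leave 66.0% unread and 0.710 equiv of partner. At load g the unread share takes 0.405 equiv. Each substrate unit moved into triple product costs 3 partner units in place of 0.613, so if the flask spends its whole charge at exactly load g, our estimate of triple product is 12.8%. This is an estimate and no bound, since it rises with the load, g is a lower limit, and carrying it over from birch is our assumption. The forecast stands above it.

1.63% substrate, 25.2% mono adduct, 5.90% double product and 4.79% triple product stand in the flask at 20 min.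

    coupling partner + mono adduct → double product + released group (k = 0.140 /M/s)
    substrate + mono adduct → side product (k = 0.500 /M/s)
    substrate + coupling partner → mono adduct + released group (k = 0.550 /M/s)
    coupling partner + double product → triple product + released group (k = 0.330 /M/s)
    double product ⇌ isomer of the product (K = 1.10, k = 0.0100 /s)

With the flask's own values the same estimate is 13.3%, and the flask's triple product lies below that, with 16.3% of the partner's charge still there. The neighbour charged with 0.280 equiv has 48.6% unread, which at load g asks 0.298 equiv of partner. Its room is 0.253 equiv, less than that, so load g does not hold in this neighbour, whose own load is at least 1.92, above g. There the coupling partner is the limiting reagent, with 1.47% of its charge left, and the neighbour holds 0.0333% triple product.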